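**Plan**

1. Retrosynthetic cuts, in order: the two ester C–O bonds; C8–O and C9–O (one osmylation); C7–O together with the C9–Si bond (allylsilane oxidation); C3–C4 (six-membered ring); C1–C2 and C1–C11 (side chain); C4–C5 and C4–C10 (one-carbon bridge).
2. Forward: eucarvone supplies the seven-membered ring (C5–C11, C13–C15); a glyoxylate carbon (C4, its carboxyl a traceless handle) is stitched across C10/C5 to close the four-membered ring; the C11 ketone is homologated to a but-3-ynoyl chain (C1–C3, C12); the six-membered enone ring is closed last; the triol esters follow.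
3. Key event: photoredox decarboxylation at C4 and addition of the cyclobutyl radical to the central carbon (C3) of an allenyl ketone made in the flask; the exocyclic CH2 then becomes the C12 methyl by conjugation.
4. Enabling feature: C4 and C11 are the two one-carbon bridges of the bicyclo[4.1.1]octene, 1,3 across the four-membered ring C4–C5–C10–C11 and about 2.2 Å apart, with the C11 chain held anti to the C6–C9 bridge, so C3 can only meet C4 and close ring C1–C2–C3–C4–C10–C11.
5. Stereochemistry: one catalytic enantioselective silyl conjugate addition sets C9 (as C–Si); C10 follows by anti aldol, C5 by the bridging, C11 by equilibration, C4 by the ring closure, C7 by anti epoxidation/desilylative opening of the allylsilane, C8 and C9 (oxygen) by osmylation anti to C7–O.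

Key step: step 10

Remark: longipinane numbering is used for all intermediates (C1 ketone carbon; C2=C3 with C12 on C3; C4 and C11 the CH groups flanking the enone; C5 and C10 (C15) the other two four-membered-ring carbons; C6 with C13/C14; C7 OH; C8 angelate; C9 isovalerate). "Syn/anti" on the one-carbon bridges refers to the C6–C9 bridge. Eucarvone is taken as purchasable.

**Route**

Step 1
Reactants: 1 eucarvone; 2 pinacol (dimethylphenylsilyl)boronate; 3 ethyl glyoxylate
Product: 5 ethyl 2-hydroxy-2-[(1R,7R)-7-(dimethylphenylsilyl)-1,4,4-trimethyl-2-oxocyclohept-5-en-1-yl]acetate (both carbinol epimers), via boron enolate 4 (not isolated)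
Conditions: CuCl (5 mol %), chiral C2-symmetric imidazolinium tetrafluoroborate (NHC precursor, 5.5 mol %, enantiomer that gives the R-configured C–Si centre), NaOt-Bu (12 mol %), THF, −78 °C; then 3, −78 → −30 °C; aq. NH4Cl
Reagents that add atoms: pinacol (dimethylphenylsilyl)boronate 2, C[Si](C)(c1ccccc1)B1OC(C)(C)C(C)(C)O1; ethyl glyoxylate 3, CCOC(=O)C=O
Why: Copper-catalysed enantioselective conjugate silylation with a silylboronate: the NHC–Cu–SiMe2Ph species adds 1,4 at C9 (the δ-carbon C7 is neopentylic) with the absolute sense fixed by the ligand, and boron enolate 4 then undergoes aldol addition to the highly electrophilic glyoxylate anti to the new C–Si bond, which makes C10 quaternary with the glyoxylate carbon (future C4) trans to silicon; the carbinol epimers are removed in step 2.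

Step 2
Reactants: 5 β-silyl aldol adduct
Product: 6 ethyl 2-oxo-2-[(1S,7R)-7-(dimethylphenylsilyl)-1,4,4-trimethyl-2-oxocyclohept-5-en-1-yl]acetate
Conditions: Dess–Martin periodinane (1.3 equiv), CH2Cl2, 0 °C → rt
Reagents that add atoms: none
Why: Dess–Martin oxidation of the secondary α-hydroxy ester to the α-keto ester; C10 is quaternary, so nothing can epimerise, and the undefined carbinol centre disappears.

Step 3
Reactants: 6 α-keto ester; 7 tert-butyldimethylsilyl triflate
Product: 8 ethyl 2-[(1S,7R)-2-(tert-butyldimethylsilyloxy)-7-(dimethylphenylsilyl)-1,4,4-trimethylcyclohepta-2,5-dien-1-yl]-2-oxoacetate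
Conditions: 7 (1.3 equiv), Et3N (2 equiv), CH2Cl2, −78 → 0 °C
Reagents that add atoms: tert-butyldimethylsilyl triflate 7, CC(C)(C)[Si](C)(C)OS(=O)(=O)C(F)(F)F
Why: Soft enolisation (silyl triflate/amine) can only go toward C5 because C10 is quaternary and the α-keto ester has no α-hydrogen; it gives the C5=C11 silyl enol ether that is the nucleophile of step 5 and removes the 1,3-dicarbonyl pattern that would invite retro-Claisen cleavage or pyrazoline formation in step 4.

Step 4
Reactants: 8 silyl enol ether keto ester; 9 p-toluenesulfonyl hydrazide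
Product: 11 ethyl 2-diazo-2-[(1R,7R)-2-(tert-butyldimethylsilyloxy)-7-(dimethylphenylsilyl)-1,4,4-trimethylcyclohepta-2,5-dien-1-yl]acetate, via tosylhydrazone 10 (not isolated)
Conditions: 9 (1.05 equiv), 4 Å MS, toluene, 50 °C; then DBU (1.5 equiv), 0 °C → rt
Reagents that add atoms: p-toluenesulfonyl hydrazide 9, Cc1ccc(cc1)S(=O)(=O)NN
Why: Condensation of the sulfonyl hydrazide with the only remaining (and activated) ketone and base-induced loss of sulfinate from the hydrazone anion (Bamford–Stevens-type diazo synthesis from an α-keto ester) give the α-diazo ester; the diazo carbon sits on quaternary C10 and so has no β-hydrogen for a later 1,2-shift, and no stereocentre is touched.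

Step 5
Reactants: 11 diazo ester
Product: 13 ethyl 2-(dimethylphenylsilyl)-1,5,5-trimethyl-8-oxobicyclo[4.1.1]oct-3-ene-7-carboxylate (C4 ester and C11 ketone in longipinane numbering; silicon on the side of the carbonyl bridge; ester syn), via siloxybicyclobutane 12 (not isolated)
Conditions: Rh2(OAc)4 (1 mol %), CH2Cl2, 0 °C → rt (slow addition of 11); then Bu4NF/AcOH (1:1, 1.2 equiv), THF, 0 °C
Reagents that add atoms: none
Why: Proposed new method: the electrophilic rhodium carbenoid at C4 is held one atom (C10) from the nucleophilic enol ether carbon C5 and adds across C5=C11 to give the push–pull siloxybicyclobutane 12 (or its ring-opened silyl-transfer form), fluoride then breaks the donor–acceptor central bond C4–C11 in a retro-aldol sense to release the C11 ketone and the C4 ester enolate, which is protonated from the open face anti to the C6–C9 bridge (ester syn; either epimer would serve); the closest known reactions are the Rh2-catalysed intramolecular bicyclobutanation of 2-diazopent-4-enoates, the cyclopropanation of silyl enol ethers by diazo esters and the fluoride opening of 2-siloxycyclopropanecarboxylates to 4-oxo esters; C5 is set by the bridging itself, because C4 can reach it only on the face of the ring on which C10 carries it.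

Step 6
Reactants: 13 bicyclic keto ester; 14 (methoxymethyl)triphenylphosphonium chloride
Product: 16 ethyl 8-formyl-2-(dimethylphenylsilyl)-1,5,5-trimethylbicyclo[4.1.1]oct-3-ene-7-carboxylate (formyl on C11 anti; ester on C4 syn), via enol ether 15 (not isolated)
Conditions: 14 (3 equiv), KN(SiMe3)2 (2.9 equiv), THF, 0 °C → rt; then 1 M aq. HCl/THF, rt; then DBU (0.2 equiv), CH2Cl2, rt
Reagents that add atoms: (methoxymethyl)triphenylphosphonium chloride 14, COC[P+](c1ccccc1)(c1ccccc1)c1ccccc1.[Cl-]; water, O
Why: Wittig methoxymethylenation of the strained cyclobutanone (not enolisable, both α-carbons are bridgeheads), acid hydrolysis of the enol ether and base equilibration of the aldehyde: the formyl group settles anti to the C6–C9 bridge because the syn position at C11 is crowded by the SiMe2Ph group on C9 and the C4 ester already occupies its own syn position, so C11 is set under thermodynamic control.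

Step 7
Reactants: 16 aldehyde ester; 17 propargyl bromide
Product: 18 ethyl 8-(1-hydroxybut-3-yn-1-yl)-2-(dimethylphenylsilyl)-1,5,5-trimethylbicyclo[4.1.1]oct-3-ene-7-carboxylate (both carbinol epimers)
Conditions: 17 (2 equiv), Zn dust (3 equiv), THF, 0 °C → rt; aq. NH4Cl
Reagents that add atoms: propargyl bromide 17, C#CCBr
Why: Barbier propargylation: the allenylzinc bromide formed in the flask adds through its γ-carbon (SE2′) to the aldehyde and leaves the ester alone, giving the homopropargylic alcohol; the carbinol epimers are removed in step 9.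

Step 8
Reactants: 18 hydroxy ester
Product: 19 8-(1-hydroxybut-3-yn-1-yl)-2-(dimethylphenylsilyl)-1,5,5-trimethylbicyclo[4.1.1]oct-3-ene-7-carboxylic acid
Conditions: LiOH (3 equiv), THF/MeOH/H2O, 40 °C; then aq. HCl to pH 3, 0 °C
Reagents that add atoms: lithium hydroxide, [Li+].[OH-]
Why: Saponification of the ethyl ester and acidification; the terminal alkyne, the allylsilane and the secondary alcohol are stable to aqueous LiOH.

Step 9
Reactants: 19 hydroxy acid
Product: 20 8-(but-3-ynoyl)-2-(dimethylphenylsilyl)-1,5,5-trimethylbicyclo[4.1.1]oct-3-ene-7-carboxylic acid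
Conditions: Dess–Martin periodinane (1.3 equiv), CH2Cl2, 0 °C → rt; non-basic work-up
Reagents that add atoms: none
Why: Dess–Martin oxidation of the homopropargylic alcohol to the β,γ-alkynyl ketone in the presence of the free acid, with a non-basic work-up so that the ketone is carried on before it isomerises.

Step 10
Reactants: 20 alkynyl ketone acid
Product: 23 (4R,5S,9R,10R,11R)-9-(dimethylphenylsilyl)longipina-2,7-dien-1-one, via allenyl ketone 21 (not isolated), via exo-methylene ketone 22 (not isolated)
Conditions: [Ir(dF(CF3)ppy)2(dtbbpy)]PF6 (2 mol %), Cs2CO3 (0.6 equiv), degassed DMF (0.005 M), 450 nm LEDs, rt; then DBU (0.5 equiv), rt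
Reagents that add atoms: none
Why: Cs2CO3 forms the carboxylate, isomerises the propargyl ketone to allenyl ketone 21 and keeps C11 epimerisable so that the side chain stays anti; the excited iridium photocatalyst oxidises the carboxylate, CO2 is lost, the planar cyclobutyl radical at C4 adds to the central allene carbon C3 (β to the ketone), the resulting α-keto allyl radical is reduced by the reduced photocatalyst to the dienolate, protonation gives 22, and DBU moves the exocyclic C3=C12 alkene into conjugation. The closest known reaction types are the photoredox decarboxylative Giese addition of carboxylic acids to enones and radical addition to the central carbon of allenyl carbonyl compounds. The six-membered ring C1–C2–C3–C4–C10–C11 closes in the 6-endo mode with respect to the C2=C3 π bond, on an sp carbon that carries nothing off the allene axis, and this turns the bicyclo[4.1.1]octene into the bridged tricycle. The only new stereocentre, C4, is dictated by the ring: the radical has lost its configuration and can bond only on the face where the C11 chain lies, so H4 ends syn to the C6–C9 bridge. The step needs attack at C3 and not at C2 (5-exo, which would give a bicyclo[2.1.1]hexane) and cyclisation ahead of reduction of the radical; the polarity match (nucleophilic radical, electrophilic C3), the 2.2 Å separation of the two one-carbon bridges and the absence of a hydrogen-atom donor in the redox-neutral cycle secure both.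

Step 11
Reactants: 23 silyl dienone; 24 3-chloroperbenzoic acid
Product: 26 (4R,5S,7R,10R,11R)-7-hydroxylongipina-2,8-dien-1-one, via epoxysilane 25 (not isolated)
Conditions: 24 (1.05 equiv), CH2Cl2, −20 → 0 °C; then Bu4NF/AcOH (1:1, 1.5 equiv), THF, 0 °C → rt
Reagents that add atoms: 3-chloroperbenzoic acid 24, O=C(OO)c1cccc(Cl)c1
Why: Peracid epoxidation of the electron-rich allylsilane alkene C7=C8 (the enone is inert) on the face opposite to silicon, then fluoride-triggered anti 1,2-elimination across Si–C9–C8–O (Peterson-type opening of a β-silyl epoxide) moves the alkene to C8=C9 and leaves the C7 oxygen on the face opposite to the one silicon occupied, which sets C7.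

Step 12
Reactants: 26 allylic alcohol; 7 tert-butyldimethylsilyl triflate
Product: 27 (4R,5S,7R,10R,11R)-7-(tert-butyldimethylsilyloxy)longipina-2,8-dien-1-one
Conditions: 7 (1.5 equiv), 2,6-lutidine (3 equiv), CH2Cl2, −78 → 0 °C
Reagents that add atoms: tert-butyldimethylsilyl triflate 7, CC(C)(C)[Si](C)(C)OS(=O)(=O)C(F)(F)F
Why: Silylation of the hindered neopentylic alcohol with the silyl triflate; both ring positions next to the enone (C11, C4) are bridgeheads and 2,6-lutidine is too weak to enolise through C12.

Step 13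
Reactants: 27 silyl ether diene
Product: 28 (4R,5S,7S,8S,9S,10R,11R)-7-(tert-butyldimethylsilyloxy)-8,9-dihydroxylongipin-2-en-1-one
Conditions: OsO4 (5 mol %), N-methylmorpholine N-oxide (1.5 equiv), acetone/H2O (5:1), rt
Reagents that add atoms: osmium tetroxide, O=[Os](=O)(=O)=O; N-methylmorpholine N-oxide, C[N+]1([O-])CCOCC1; water, O
Why: Upjohn dihydroxylation of the isolated cis alkene C8=C9 (the trisubstituted enone reacts far more slowly); osmium approaches anti to the bulky allylic silyloxy group at C7, which places the C8/C9 cis-diol on the side of the C11 bridge, trans to the C7 oxygen as required.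

Step 14
Reactants: 28 diol; 29 angelic acid; 30 2,4,6-trichlorobenzoyl chloride
Product: 32 (4R,5S,7S,8S,9S,10R,11R)-8-angeloyloxy-7-(tert-butyldimethylsilyloxy)-9-hydroxylongipin-2-en-1-one, via mixed anhydride 31 (not isolated)
Conditions: 29 (1.5 equiv), 30 (1.5 equiv), Et3N (1.6 equiv), toluene, rt; then 28, toluene, 75 °C
Reagents that add atoms: angelic acid 29, C/C=C(/C)C(=O)O
Why: Yamaguchi-type acylation with the preformed mixed anhydride of angelic acid (no nucleophilic catalyst, conditions known to keep the Z geometry); the C8 hydroxyl, flanked by two CH groups, should be acylated ahead of the neopentylic C9 hydroxyl next to quaternary C10.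

Step 15
Reactants: 32 mono-angelate; 33 isovaleric anhydride
Product: 34 (4R,5S,7S,8S,9S,10R,11R)-8-angeloyloxy-7-(tert-butyldimethylsilyloxy)-9-(3-methylbutanoyloxy)longipin-2-en-1-one
Conditions: 33 (3 equiv), DMAP (0.2 equiv), pyridine, CH2Cl2, rt
Reagents that add atoms: isovaleric anhydride 33, CC(C)CC(=O)OC(=O)CC(C)C
Why: DMAP-catalysed acylation of the remaining hindered C9 hydroxyl with the anhydride at room temperature; C7 is blocked as its silyl ether and the angelate should not isomerise under these mild conditions.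

Step 16
Reactants: 34 silyl-protected diester
Product: 35 (4R,5S,7S,8R,9S,10R,11R)-8-angeloyloxy-7-hydroxy-9-(3-methylbutanoyloxy)longipin-2-en-1-one (target)
Conditions: HF·pyridine, pyridine, THF, 0 °C → rt
Reagents that add atoms: none
Why: Acidic fluoride cleavage of the silyl ether frees the C7 hydroxyl without the acyl migration or angelate isomerisation that basic fluoride could cause; no stereocentre is affected.

**Compound list**

1 | eucarvone (2,6,6-trimethylcyclohepta-2,4-dien-1-one) | CC1=CC=CC(C)(C)CC1=O | starting material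
2 | pinacol (dimethylphenylsilyl)boronate | C[Si](C)(c1ccccc1)B1OC(C)(C)C(C)(C)O1 | starting material
3 | ethyl glyoxylate | CCOC(=O)C=O | starting material
4 | boron enolate: 2-{[(3R)-3-(dimethylphenylsilyl)-2,6,6-trimethylcyclohepta-1,4-dien-1-yl]oxy}-4,4,5,5-tetramethyl-1,3,2-dioxaborolane | CC1=C(OB2OC(C)(C)C(C)(C)O2)CC(C)(C)C=C[C@H]1[Si](C)(C)c1ccccc1 | intermediate (not isolated)
5 | ethyl 2-hydroxy-2-[(1R,7R)-7-(dimethylphenylsilyl)-1,4,4-trimethyl-2-oxocyclohept-5-en-1-yl]acetate (silicon trans to the acetate carbon; carbinol centre undefined) | CCOC(=O)C(O)[C@@]1(C)[C@H]([Si](C)(C)c2ccccc2)C=CC(C)(C)CC1=O | intermediate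
6 | ethyl 2-oxo-2-[(1S,7R)-7-(dimethylphenylsilyl)-1,4,4-trimethyl-2-oxocyclohept-5-en-1-yl]acetate | CCOC(=O)C(=O)[C@@]1(C)[C@H]([Si](C)(C)c2ccccc2)C=CC(C)(C)CC1=O | intermediate
7 | tert-butyldimethylsilyl triflate | CC(C)(C)[Si](C)(C)OS(=O)(=O)C(F)(F)F | starting material
8 | ethyl 2-[(1S,7R)-2-(tert-butyldimethylsilyloxy)-7-(dimethylphenylsilyl)-1,4,4-trimethylcyclohepta-2,5-dien-1-yl]-2-oxoacetate | CCOC(=O)C(=O)[C@@]1(C)[C@H]([Si](C)(C)c2ccccc2)C=CC(C)(C)C=C1O[Si](C)(C)C(C)(C)C | intermediate
9 | p-toluenesulfonyl hydrazide | Cc1ccc(cc1)S(=O)(=O)NN | starting material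
10 | tosylhydrazone of 8 at the α-keto ester carbonyl | CCOC(=O)C(=NNS(=O)(=O)c1ccc(C)cc1)[C@@]1(C)[C@H]([Si](C)(C)c2ccccc2)C=CC(C)(C)C=C1O[Si](C)(C)C(C)(C)C | intermediate (not isolated)
11 | ethyl 2-diazo-2-[(1R,7R)-2-(tert-butyldimethylsilyloxy)-7-(dimethylphenylsilyl)-1,4,4-trimethylcyclohepta-2,5-dien-1-yl]acetate | CCOC(=O)C(=[N+]=[N-])[C@@]1(C)[C@H]([Si](C)(C)c2ccccc2)C=CC(C)(C)C=C1O[Si](C)(C)C(C)(C)C | intermediate
12 | siloxybicyclobutane: tricyclic ester with the extra C4–C11 central bond, OTBS on C11 and CO2Et on C4 | CCOC(=O)[C@@]12[C@@]3(C)[C@H]([Si](C)(C)c4ccccc4)C=CC(C)(C)[C@@H]1[C@@]23O[Si](C)(C)C(C)(C)C | intermediate (not isolated)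
13 | ethyl 2-(dimethylphenylsilyl)-1,5,5-trimethyl-8-oxobicyclo[4.1.1]oct-3-ene-7-carboxylate (silicon on the side of the carbonyl bridge; ester syn to the four-carbon bridge) | CCOC(=O)[C@H]1[C@@]2(C)[C@H]([Si](C)(C)c3ccccc3)C=CC(C)(C)[C@@H]1C2=O | intermediate
14 | (methoxymethyl)triphenylphosphonium chloride | COC[P+](c1ccccc1)(c1ccccc1)c1ccccc1.[Cl-] | starting material
15 | ethyl 8-(methoxymethylidene)-2-(dimethylphenylsilyl)-1,5,5-trimethylbicyclo[4.1.1]oct-3-ene-7-carboxylate (enol ether geometry undefined) | CCOC(=O)[C@H]1[C@@]2(C)[C@H]([Si](C)(C)c3ccccc3)C=CC(C)(C)[C@@H]1C2=COC | intermediate (not isolated)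
16 | ethyl 8-formyl-2-(dimethylphenylsilyl)-1,5,5-trimethylbicyclo[4.1.1]oct-3-ene-7-carboxylate (formyl anti, ester syn to the four-carbon bridge) | CCOC(=O)[C@H]1[C@@]2(C)[C@H]([Si](C)(C)c3ccccc3)C=CC(C)(C)[C@@H]1[C@H]2C=O | intermediate
17 | propargyl bromide | C#CCBr | starting material
18 | ethyl 8-(1-hydroxybut-3-yn-1-yl)-2-(dimethylphenylsilyl)-1,5,5-trimethylbicyclo[4.1.1]oct-3-ene-7-carboxylate (carbinol centre undefined) | CCOC(=O)[C@H]1[C@@]2(C)[C@H]([Si](C)(C)c3ccccc3)C=CC(C)(C)[C@@H]1[C@H]2C(O)CC#C | intermediate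
19 | 8-(1-hydroxybut-3-yn-1-yl)-2-(dimethylphenylsilyl)-1,5,5-trimethylbicyclo[4.1.1]oct-3-ene-7-carboxylic acid | OC(=O)[C@H]1[C@@]2(C)[C@H]([Si](C)(C)c3ccccc3)C=CC(C)(C)[C@@H]1[C@H]2C(O)CC#C | intermediate
20 | 8-(but-3-ynoyl)-2-(dimethylphenylsilyl)-1,5,5-trimethylbicyclo[4.1.1]oct-3-ene-7-carboxylic acid | OC(=O)[C@H]1[C@@]2(C)[C@H]([Si](C)(C)c3ccccc3)C=CC(C)(C)[C@@H]1[C@H]2C(=O)CC#C | intermediate
21 | 8-(buta-2,3-dienoyl)-2-(dimethylphenylsilyl)-1,5,5-trimethylbicyclo[4.1.1]oct-3-ene-7-carboxylic acid (as its carboxylate in the flask) | OC(=O)[C@H]1[C@@]2(C)[C@H]([Si](C)(C)c3ccccc3)C=CC(C)(C)[C@@H]1[C@H]2C(=O)C=C=C | intermediate (not isolated)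
22 | (4R,5S,9R,10R,11R)-9-(dimethylphenylsilyl)longipina-3(12),7-dien-1-one | C1=CC(C)(C)[C@@H]2[C@H]3C(=O)CC(=C)[C@@H]2[C@@]3(C)[C@@H]1[Si](C)(C)c1ccccc1 | intermediate (not isolated)
23 | (4R,5S,9R,10R,11R)-9-(dimethylphenylsilyl)longipina-2,7-dien-1-one | C1=CC(C)(C)[C@@H]2[C@H]3C(=O)C=C(C)[C@@H]2[C@@]3(C)[C@@H]1[Si](C)(C)c1ccccc1 | intermediate
24 | 3-chloroperbenzoic acid | O=C(OO)c1cccc(Cl)c1 | starting material
25 | 7,8-epoxide of 23, oxygen on the face opposite to silicon | O1[C@H]2[C@@H]1C(C)(C)[C@@H]3[C@H]4C(=O)C=C(C)[C@@H]3[C@@]4(C)[C@@H]2[Si](C)(C)c1ccccc1 | intermediate (not isolated)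
26 | (4R,5S,7R,10R,11R)-7-hydroxylongipina-2,8-dien-1-one | O[C@H]1C(C)(C)[C@@H]2[C@H]3C(=O)C=C(C)[C@@H]2[C@@]3(C)C=C1 | intermediate
27 | (4R,5S,7R,10R,11R)-7-(tert-butyldimethylsilyloxy)longipina-2,8-dien-1-one | CC(C)(C)[Si](C)(C)O[C@H]1C(C)(C)[C@@H]2[C@H]3C(=O)C=C(C)[C@@H]2[C@@]3(C)C=C1 | intermediate
28 | (4R,5S,7S,8S,9S,10R,11R)-7-(tert-butyldimethylsilyloxy)-8,9-dihydroxylongipin-2-en-1-one | O[C@@H]1[C@@H](O[Si](C)(C)C(C)(C)C)C(C)(C)[C@@H]2[C@H]3C(=O)C=C(C)[C@@H]2[C@@]3(C)[C@@H]1O | intermediate
29 | angelic acid ((Z)-2-methylbut-2-enoic acid) | C/C=C(/C)C(=O)O | starting material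
30 | 2,4,6-trichlorobenzoyl chloride | ClC(=O)c1c(Cl)cc(Cl)cc1Cl | starting material
31 | angelic 2,4,6-trichlorobenzoic anhydride | C/C=C(/C)C(=O)OC(=O)c1c(Cl)cc(Cl)cc1Cl | intermediate (not isolated)
32 | (4R,5S,7S,8S,9S,10R,11R)-8-angeloyloxy-7-(tert-butyldimethylsilyloxy)-9-hydroxylongipin-2-en-1-one | C/C=C(/C)C(=O)O[C@@H]1[C@@H](O[Si](C)(C)C(C)(C)C)C(C)(C)[C@@H]2[C@H]3C(=O)C=C(C)[C@@H]2[C@@]3(C)[C@@H]1O | intermediate
33 | isovaleric anhydride | CC(C)CC(=O)OC(=O)CC(C)C | starting material
34 | (4R,5S,7S,8S,9S,10R,11R)-8-angeloyloxy-7-(tert-butyldimethylsilyloxy)-9-(3-methylbutanoyloxy)longipin-2-en-1-one | C/C=C(/C)C(=O)O[C@@H]1[C@@H](O[Si](C)(C)C(C)(C)C)C(C)(C)[C@@H]2[C@H]3C(=O)C=C(C)[C@@H]2[C@@]3(C)[C@@H]1OC(=O)CC(C)C | intermediate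
35 | (4R,5S,7S,8R,9S,10R,11R)-8-angeloyloxy-7-hydroxy-9-(3-methylbutanoyloxy)longipin-2-en-1-one | C/C=C(/C)C(=O)O[C@@H]1[C@@H](O)C(C)(C)[C@@H]2[C@H]3C(=O)C=C(C)[C@@H]2[C@@]3(C)[C@@H]1OC(=O)CC(C)C | target

**Count**

Total steps: 16. Longest linear sequence: 16 steps (from 1).

**Steps most likely to fail**

Step 5. The carbenoid may be diverted into cyclopropanation of the C7=C8 alkene, C–H insertion or dimerisation before the enol ether captures it, or the silyl enol ether may be lost beforehand. The fallback sets out from 6 and comes back at 13. Irradiation of α-keto ester 6 (λ > 350 nm, benzene) should effect a Norrish–Yang photocyclisation: 1,5-hydrogen transfer from C5 to the excited keto group and closure of the 1,4-biradical at C4–C5 would give ethyl 7-hydroxy-2-(dimethylphenylsilyl)-1,5,5-trimethyl-8-oxobicyclo[4.1.1]oct-3-ene-7-carboxylate F1. Acylation with methyl chlorooxoacetate/pyridine/DMAP would give the methyl oxalate F2. Bu3SnH/AIBN (toluene, 100 °C) would then remove the tertiary oxygen through the α-ester radical, hydrogen being delivered from the open anti face, to give 13.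

Step 10. The C4 radical may be reduced before it cyclises (hydrodecarboxylation), may attack C2, or the carboxylate may add to the allenone in a polar conjugate addition. The fallback sets out from 19 and comes back at 23. Hydroxy acid 19 would be converted with 1-hydroxypyridine-2(1H)-thione and DCC into its Barton ester F3. Irradiation with slow addition of Bu3SnH would release CO2, and the C4 radical would close 6-exo-dig onto the internal carbon of the unactivated terminal alkyne at the alcohol oxidation level to give the exocyclic-methylene alcohol 9-(dimethylphenylsilyl)longipina-3(12),7-dien-1-ol F4. Dess–Martin oxidation of F4 would give 22, and DBU would isomerise 22 to 23.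

Step 1. The silyl nucleophile may add 1,6 at C7, the α-methyl enone may give poor enantio-induction, or the boron enolate may fail to add to the glyoxylate (or revert by retro-aldol). The fallback sets out from 1 and comes back at 5. Rhodium/BINAP-catalysed asymmetric 1,4-addition of 2 to 1 in aqueous dioxane ([Rh(cod)2]OTf, one enantiomer of BINAP, Et3N, 50 °C) would give the β-silyl ketone 3-(dimethylphenylsilyl)-2,6,6-trimethylcyclohept-4-en-1-one F5. Me3SiCl/Et3N/DMF under equilibrating conditions (80 °C) would give the more substituted C10=C11 trimethylsilyl enol ether F6. Sc(OTf)3-catalysed Mukaiyama aldol addition of F6 to 3, again anti to silicon, would give 5 after aqueous work-up.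

Further compounds
F1 | step 5 | ethyl 7-hydroxy-2-(dimethylphenylsilyl)-1,5,5-trimethyl-8-oxobicyclo[4.1.1]oct-3-ene-7-carboxylate | CCOC(=O)C1(O)[C@@]2(C)[C@H]([Si](C)(C)c3ccccc3)C=CC(C)(C)[C@@H]1C2=O
F2 | step 5 | methyl oxalate ester of F1 at the tertiary hydroxyl | CCOC(=O)C1(OC(=O)C(=O)OC)[C@@]2(C)[C@H]([Si](C)(C)c3ccccc3)C=CC(C)(C)[C@@H]1C2=O
F3 | step 10 | Barton ester (2-thioxopyridin-1(2H)-yl ester) of 19 | S=c1ccccn1OC(=O)[C@H]1[C@@]2(C)[C@H]([Si](C)(C)c3ccccc3)C=CC(C)(C)[C@@H]1[C@H]2C(O)CC#C
F4 | step 10 | 9-(dimethylphenylsilyl)longipina-3(12),7-dien-1-ol (carbinol centre undefined) | C1=CC(C)(C)[C@@H]2[C@H]3C(O)CC(=C)[C@@H]2[C@@]3(C)[C@@H]1[Si](C)(C)c1ccccc1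
F5 | step 1 | 3-(dimethylphenylsilyl)-2,6,6-trimethylcyclohept-4-en-1-one (C2 undefined) | CC1[C@H]([Si](C)(C)c2ccccc2)C=CC(C)(C)CC1=O
F6 | step 1 | trimethylsilyl enol ether of F5 (1-trimethylsilyloxy-cyclohepta-1,4-diene) | CC1=C(O[Si](C)(C)C)CC(C)(C)C=C[C@H]1[Si](C)(C)c1ccccc1
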